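Conventions: labdane numbering (C1–C20) is used for positions; β is the face of the C10 methyl group; TBS = tert-butyldimethylsilyl.
Assumption: compounds 1, 2, 4, 8 and 19 are taken as catalogue chemicals. The enantiomer of the bis(oxazoline) ligand in step 7 and its fallback is chosen so that the normal labdane series is formed.

## The problem

The target is a normal-series labdane: a trans-fused decalin (rings A and B) with five stereocentres (C4, C5, C10, C8, C9) and an achiral α-substituted butenolide (C13–C16) on a two-carbon tether (C11–C12). C4 and C10 are quaternary, and the C19 carboxyl on C4 is axial, syn to the C10 methyl, so it can only be unmasked by alkyl–oxygen cleavage, not by hydrolysis at the carbonyl. C8 (equatorial CH2OH, 8β-H) and C9 (equatorial side chain) are trans. C8 is the one centre that can be corrected by equilibration, and only while C17 is a carbonyl; hydroboration of the usual 8(17)-alkene attacks the α face and gives the axial epimer. Three oxidised carbons (C19 acid, C17 alcohol, C16 lactone) must be told apart, and the butenolide survives neither hydride reagents nor strong base, so it has to arrive after C17 is reduced. C1–C3, C6, C7, C11 and C12 are bare, so any helper group must be removed again. The feature that opens the problem is that the two ring carbons bearing oxidised substituents, C4 (C19) and C8 (C17), are the outer ends of the two bonds, C4–C5 and C9–C10, that close rings A and B. A radical at C4 (stabilised by C19 and a temporary C3 ketone) and an acceptor alkene C8=C9 (activated by C17) bracket the electron-rich C5=C10 alkene, so one polarity-alternating radical chain can close both rings.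

## Retrosynthesis

**22 ⇒ 21 ⇒ 18 + 19.** The tert-butyl O–C bond and the C12–C13 bond are cut. The butenolide is bought as 3-bromofuran-2(5H)-one 19 and joined last, by B-alkyl Suzuki coupling of the 9-BBN adduct 20 of vinyl alcohol 18. Lactone-enolate alkylation would need a protected C17 hydroxyl and a separate dehydrogenation. The forward step needs chemoselective hydroboration and a mild base.

**18 ⇒ 17 ⇒ 16 ⇒ 15.** C17 is taken back to a methyl ester, and the vinyl group to the C12 silyl ether through bromide 16. Keeping C17 at the ester level until the core is finished lets C8 be equilibrated. The axial tert-butyl ester at C4 is hindered enough to survive the reduction of the C17 ester.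

**15 ⇒ 13 ⇒ 11.** The C4–CH3 bond is cut and a C3 ketone restored (removed forward through tosylhydrazone 14). In β-keto ester 11 the methyl group enters C4 on the α face, anti to the C10 methyl, which gives the axial C19 ester. The same base first equilibrates C8 through enolate 12.

**11 ⇒ 10 (key).** Bonds C4–C5 and C9–C10 are cut together. The precursor 10 is acyclic, with no stereocentre that matters and two defined alkenes. Against a cationic cyclisation, the radical version accepts a carboxyl at C4 and a carbonyl at C17. The forward reaction must deliver 6-endo closure twice, trans fusion, an equatorial C9 chain and one enantiomer; a chiral Lewis acid chelated to the β-keto ester is asked to supply the last.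

**10 ⇒ 9 ⇒ 7 + 8.** The C4–Br bond and then the C1–C2 bond are cut: γ-alkylation of the dianion of tert-butyl 3-oxobutanoate 8 with allylic bromide 7.

**7 ⇒ 6 ⇒ 5 ⇒ 3 + 4; 3 ⇒ 1 + 2.** The E-allylic bromide comes from SeO2 oxidation of the E-methyl of a prenyl terminus (6 from 5). The Z-enoate C8=C9 comes from a Z-selective olefination of aldehyde 4 with phosphonate 3, which is made from 1 and 2.

## Roads not taken

**Alternative 1:** biomimetic cation–olefin bicyclisation, the most obvious route. The cuts are the same C4–C5 and C9–C10 bonds, made by protonative cyclisation of triene A1 to the labd-8(17)-ene A2.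
- A cation at C4 cannot carry a carboxyl, so C19 must enter as a Z-CH2OR group. That geometry is not available from allylic oxidation, and two redox steps follow later.
- The exocyclic alkene must then be hydroborated, which gives the axial C17 alcohol and costs an oxidation–epimerisation–reduction loop.
- Three primary oxygens (C12, C17, C19) would have to be differentiated.
- The chosen plan brings C19 and C17 in at the carboxyl level and uses them as the control elements of the cyclisation.

**Alternative 2:** ring-by-ring relay from (S)-Wieland–Miescher ketone A3. The cuts are C4–C19/C4–CH3 (reductive carboxylation and methylation), C8–C17 (acylation of the C9 ketone to A4) and C9–C11 (enol triflate coupling, then enoate reduction).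
- Each stereocentre is set in its own step, and the C9 ketone needs protection.
- The sp2–sp3 coupling at C9 sits next to quaternary C10.
- The sequence is roughly twice as long. The chosen plan sets C5, C9 and C10 and both rings in one step.

**Alternative 3:** degradation of podocarpic acid A5, which buys C4, C5 and C10. Ring C is dearomatised by Birch reduction to enone A6, and the C13–C14 bond is then cleaved so that C14 becomes C17.
- The oxygen sits at C12, so cleavage between C13 and C14 needs extra functionalisation.
- C13 is lost and must be rebuilt.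
- The hindered acid must first be masked as an ester that can be removed later.
- The starting material is costly and the route is long and degradative.

Key step: step 7

## Route

Step 1
Reactants: 1 methyl 2-[bis(2,2,2-trifluoroethoxy)phosphoryl]acetate; 2 5-bromo-2-methylpent-2-ene
Product: 3 methyl 2-[bis(2,2,2-trifluoroethoxy)phosphoryl]-6-methylhept-5-enoate (racemic)
Conditions: NaH, NaI (cat.), DMSO, rt to 50 °C
Reagents that add atoms: none
Why: SN2 C-alkylation of the stabilised phosphonate carbanion by a primary homoallylic bromide; the new stereocentre is lost in step 2.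

Step 2
Reactants: 3; 4 3-[(tert-butyldimethylsilyl)oxy]propanal
Product: 5 methyl (2Z)-5-[(tert-butyldimethylsilyl)oxy]-2-(4-methylpent-3-en-1-yl)pent-2-enoate
Conditions: KN(SiMe3)2, 18-crown-6, THF, –78 °C
Reagents that add atoms: none
Why: Still–Gennari olefination; the electron-poor phosphonate eliminates from the kinetic adduct and should put the ester cis to the new chain (C7 trans to C11), the geometry that later places C11 equatorial at C9.

Step 3
Reactants: 5
Product: 6 methyl (2Z)-5-[(tert-butyldimethylsilyl)oxy]-2-[(3E)-5-hydroxy-4-methylpent-3-en-1-yl]pent-2-enoate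
Conditions: SeO2 (cat.), tBuOOH, CH2Cl2, rt
Reagents that add atoms: tert-butyl hydroperoxide, CC(C)(C)OO (its oxygen reaches the product through SeO2)
Why: Riley-type allylic oxidation (ene reaction, then [2,3] shift) at the electron-rich trisubstituted alkene; it should oxidise the E-methyl and give the E-allylic alcohol, while the enoate alkene is deactivated.

Step 4
Reactants: 6
Product: 7 methyl (2Z)-2-[(3E)-5-bromo-4-methylpent-3-en-1-yl]-5-[(tert-butyldimethylsilyl)oxy]pent-2-enoate
Conditions: CBr4, PPh3, CH2Cl2, 0 °C
Reagents that add atoms: tetrabromomethane, BrC(Br)(Br)Br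
Why: Appel bromination of a primary allylic alcohol; SN2 at carbon, so the alkene geometry should be kept.

Step 5
Reactants: 7; 8 tert-butyl 3-oxobutanoate
Product: 9 tert-butyl (6E,10Z)-13-[(tert-butyldimethylsilyl)oxy]-10-(methoxycarbonyl)-6-methyl-3-oxotrideca-6,10-dienoate
Conditions: 8, NaH then n-BuLi, THF, 0 °C; 7, –78 to 0 °C; 1 M HCl
Reagents that add atoms: none
Why: γ-alkylation of the acetoacetate dianion; the terminal carbanion displaces the allylic bromide at low temperature, and the α,β-disubstituted enoate is a poor Michael acceptor.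

Step 6
Reactants: 9
Product: 10 tert-butyl (6E,10Z)-2-bromo-13-[(tert-butyldimethylsilyl)oxy]-10-(methoxycarbonyl)-6-methyl-3-oxotrideca-6,10-dienoate (racemic at C2)
Conditions: N-bromosuccinimide, Mg(ClO4)2 (cat.), EtOAc, 0 °C
Reagents that add atoms: N-bromosuccinimide, O=C1CCC(=O)N1Br
Why: electrophilic α-bromination of the Mg-activated β-keto ester enol, which is far more nucleophilic than either alkene; the C2 stereocentre becomes the radical carbon.

Step 7
Reactants: 10
Product: 11 bicyclic keto diester (3-oxo; 4α-CO2tBu with enolisable 4β-H; 5α-H; 8β-CO2Me; 9α-H; 10β-CH3; C9 chain CH2CH2OTBS)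
Conditions: Mg(ClO4)2 (1.1 equiv), 2,2'-(propane-2,2-diyl)bis(4-tert-butyl-4,5-dihydro-1,3-oxazole) (1.2 equiv, of the enantiomeric series that gives 11), 4 Å MS, toluene/CH2Cl2, –78 °C; Et3B (cat.)/air; Bu3SnH (syringe pump)
Reagents that add atoms: none
Why: Proposed new method: bromine abstraction from the Mg·bis(oxazoline) chelate of 10 gives an electrophilic 1,3-dicarbonyl radical at C4 that adds 6-endo-trig to C5 of the electron-rich E-alkene; the nucleophilic tertiary C10 radical then adds 6-endo-trig to C9, the β-carbon of the Z-enoate, and the electrophilic C8 radical is reduced by Bu3SnH, so every radical meets a polarity-matched partner; the closest known reaction types are the chiral-Lewis-acid-templated atom-transfer radical bicyclisation of unsaturated α-bromo β-keto esters and the 6-endo relay of tertiary radicals through α-substituted acrylonitrile units in radical polyene cyclisations. Ring A should close 6-endo because the ketone lies inside the forming ring and C10 carries the methyl group; ring B should close 6-endo because 5-exo attack would hit the fully substituted, electronically mismatched α-carbon C8. The absolute configuration at C5 is set by the ligand, which shields one face of the planar chelated radical. C10 follows from the chair–chair transition state (anti addition across the E-alkene, trans fusion), C9 from the Z-enoate geometry, which puts C11 equatorial, and C8 from hydrogen delivery to the less hindered α face (axial ester expected; any 8α-ester converges in step 8), while C4 stays enolisable. The step needs ring closure to outrun hydrogen transfer to the first radical, which slow addition of Bu3SnH and Lewis-acid acceleration of the first closure should secure.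

Step 8
Reactants: 11
Product: 13 keto diester (3-oxo; 4β-CO2tBu; 4α-CH3; 8α-CO2Me; C9 chain CH2CH2OTBS), via potassium enolate 12 (not isolated)
Conditions: tBuOK (3 equiv), tBuOH/THF, 40 °C; then MeI, 0 °C to rt
Reagents that add atoms: iodomethane, CI
Why: tBuOK should first equilibrate the C8 ester to the equatorial 8α epimer (relief of the 1,3-diaxial contact with the C10 methyl) while the β-keto ester is protected as enolate 12; C-methylation of 12 should then occur on the α face, anti to the axial C10 methyl, as is usual for 3-oxo-4-alkoxycarbonyl trans-decalins, giving the axial C19 ester.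

Step 9
Reactants: 13
Product: 15 3-deoxy diester (4β-CO2tBu; 4α-CH3; 8α-CO2Me; C9 chain CH2CH2OTBS), via C3 tosylhydrazone 14 (not isolated)
Conditions: 4-methylbenzenesulfonohydrazide, EtOH, 70 °C; then catecholborane, CHCl3, 0 °C; NaOAc·3H2O, 65 °C
Reagents that add atoms: none
Why: hydrazone formation followed by catecholborane reduction and acetate-induced loss of sulfinate and N2; this non-basic deoxygenation spares the non-enolisable β-keto ester from retro-Claisen cleavage and leaves esters and silyl ether alone.

Step 10
Reactants: 15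
Product: 16 bromide (4β-CO2tBu; 8α-CO2Me; C9 chain CH2CH2Br)
Conditions: Ph3PBr2, CH2Cl2, 0 °C to rt
Reagents that add atoms: dibromotriphenylphosphorane, BrP(Br)(c1ccccc1)(c1ccccc1)c1ccccc1
Why: direct conversion of a primary silyl ether into the bromide through an oxyphosphonium ion and SN2 by bromide; the hindered esters should be untouched.

Step 11
Reactants: 16
Product: 17 vinyl diester (4β-CO2tBu; 8α-CO2Me; vinyl group on C9)
Conditions: tBuOK, DMSO/THF, rt
Reagents that add atoms: none
Why: E2 elimination with a bulky base in a dipolar solvent should give the terminal alkene; C8 is already the thermodynamic epimer, so the base cannot erode it.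

Step 12
Reactants: 17
Product: 18 tert-butyl 5-ethenyl-6-(hydroxymethyl)-1,4a-dimethyldecahydronaphthalene-1-carboxylate (4β-CO2tBu; 8α-CH2OH; 9-vinyl)
Conditions: iBu2AlH, CH2Cl2, –78 °C; aq. potassium sodium tartrate
Reagents that add atoms: none
Why: the secondary, equatorial methyl ester is reduced; the axial neopentyl tert-butyl ester at C4, shielded by the C10 methyl, should survive at –78 °C.

Step 13
Reactants: 18; 19 3-bromofuran-2(5H)-one
Product: 21 tert-butyl ester of the target (17-OH; butenolide in place), via bis(9-BBN) adduct 20 (not isolated)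
Conditions: 9-BBN (2.5 equiv), THF, rt; then 19, PdCl2(dppf) (5 mol%), AsPh3, Cs2CO3, DMF/H2O, rt
Reagents that add atoms: none
Why: anti-Markovnikov hydroboration of the monosubstituted alkene (the hydroxyl is carried as its borinate), then B-alkyl Suzuki–Miyaura coupling with the α-bromo enoate 19, a reaction type known for α-halo enones; no stereocentre is touched, and the butenolide enters only after all hydride and strong-base steps.

Step 14
Reactants: 21
Product: 22 CNP0562063.1 (17-hydroxylabd-13-en-16,15-olid-19-oic acid; 4β-CO2H, 5α-H, 8β-H, 9α-H, 10β-CH3)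
Conditions: CF3CO2H/CH2Cl2 (1:4), 0 °C to rt; aqueous methanolic work-up at pH 7
Reagents that add atoms: none
Why: acidolysis through the tert-butyl cation (AAL1) frees the hindered axial acid without attack at the carbonyl; butenolide and primary alcohol are stable to CF3CO2H, and any trifluoroacetate is cleaved in the work-up.

## Compound list

1 | methyl 2-[bis(2,2,2-trifluoroethoxy)phosphoryl]acetate | COC(=O)CP(=O)(OCC(F)(F)F)OCC(F)(F)F | starting material
2 | 5-bromo-2-methylpent-2-ene | CC(C)=CCCBr | starting material
3 | methyl 2-[bis(2,2,2-trifluoroethoxy)phosphoryl]-6-methylhept-5-enoate (racemic) | COC(=O)C(CCC=C(C)C)P(=O)(OCC(F)(F)F)OCC(F)(F)F | intermediate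
4 | 3-[(tert-butyldimethylsilyl)oxy]propanal | CC(C)(C)[Si](C)(C)OCCC=O | starting material
5 | methyl (2Z)-5-[(tert-butyldimethylsilyl)oxy]-2-(4-methylpent-3-en-1-yl)pent-2-enoate | COC(=O)/C(CCC=C(C)C)=C\CCO[Si](C)(C)C(C)(C)C | intermediate
6 | methyl (2Z)-5-[(tert-butyldimethylsilyl)oxy]-2-[(3E)-5-hydroxy-4-methylpent-3-en-1-yl]pent-2-enoate | COC(=O)/C(CC/C=C(\C)CO)=C\CCO[Si](C)(C)C(C)(C)C | intermediate
7 | methyl (2Z)-2-[(3E)-5-bromo-4-methylpent-3-en-1-yl]-5-[(tert-butyldimethylsilyl)oxy]pent-2-enoate | COC(=O)/C(CC/C=C(\C)CBr)=C\CCO[Si](C)(C)C(C)(C)C | intermediate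
8 | tert-butyl 3-oxobutanoate | CC(=O)CC(=O)OC(C)(C)C | starting material
9 | tert-butyl (6E,10Z)-13-[(tert-butyldimethylsilyl)oxy]-10-(methoxycarbonyl)-6-methyl-3-oxotrideca-6,10-dienoate | CC(C)(C)OC(=O)CC(=O)CC/C(C)=C/CC/C(C(=O)OC)=C/CCO[Si](C)(C)C(C)(C)C | intermediate
10 | tert-butyl (6E,10Z)-2-bromo-13-[(tert-butyldimethylsilyl)oxy]-10-(methoxycarbonyl)-6-methyl-3-oxotrideca-6,10-dienoate (racemic at C2) | CC(C)(C)OC(=O)C(Br)C(=O)CC/C(C)=C/CC/C(C(=O)OC)=C/CCO[Si](C)(C)C(C)(C)C | intermediate
11 | 5-tert-butyl 2-methyl 1-{2-[(tert-butyldimethylsilyl)oxy]ethyl}-8a-methyl-6-oxodecahydronaphthalene-2,5-dicarboxylate; labdane numbering: 3-oxo, 4α-CO2tBu (4β-H, enolisable), 5α-H, 8β-CO2Me (8α-H, kinetic), 9α-H, 10β-CH3 | C[C@]12CCC(=O)[C@@H](C(=O)OC(C)(C)C)[C@@H]1CC[C@H](C(=O)OC)[C@@H]2CCO[Si](C)(C)C(C)(C)C | intermediate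
12 | potassium C3 enolate of the 8α-CO2Me epimer of 11 | C[C@]12CCC([O-])=C(C(=O)OC(C)(C)C)[C@@H]1CC[C@@H](C(=O)OC)[C@@H]2CCO[Si](C)(C)C(C)(C)C.[K+] | intermediate
13 | 5-tert-butyl 2-methyl 1-{2-[(tert-butyldimethylsilyl)oxy]ethyl}-5,8a-dimethyl-6-oxodecahydronaphthalene-2,5-dicarboxylate; 3-oxo, 4β-CO2tBu, 4α-CH3, 5α-H, 8α-CO2Me (8β-H), 9α-H, 10β-CH3 | C[C@]12CCC(=O)[C@](C)(C(=O)OC(C)(C)C)[C@@H]1CC[C@@H](C(=O)OC)[C@@H]2CCO[Si](C)(C)C(C)(C)C | intermediate
14 | C3 4-methylbenzenesulfonylhydrazone of 13 | C[C@]12CC/C(=N\NS(=O)(=O)c3ccc(C)cc3)[C@](C)(C(=O)OC(C)(C)C)[C@@H]1CC[C@@H](C(=O)OC)[C@@H]2CCO[Si](C)(C)C(C)(C)C | intermediate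
15 | 5-tert-butyl 2-methyl 1-{2-[(tert-butyldimethylsilyl)oxy]ethyl}-5,8a-dimethyldecahydronaphthalene-2,5-dicarboxylate; 4β-CO2tBu, 4α-CH3, 5α-H, 8α-CO2Me, 9α-H, 10β-CH3 | C[C@]12CCC[C@](C)(C(=O)OC(C)(C)C)[C@@H]1CC[C@@H](C(=O)OC)[C@@H]2CCO[Si](C)(C)C(C)(C)C | intermediate
16 | 5-tert-butyl 2-methyl 1-(2-bromoethyl)-5,8a-dimethyldecahydronaphthalene-2,5-dicarboxylate; same configurations as 15 | C[C@]12CCC[C@](C)(C(=O)OC(C)(C)C)[C@@H]1CC[C@@H](C(=O)OC)[C@@H]2CCBr | intermediate
17 | 5-tert-butyl 2-methyl 1-ethenyl-5,8a-dimethyldecahydronaphthalene-2,5-dicarboxylate; same configurations as 15 | C[C@]12CCC[C@](C)(C(=O)OC(C)(C)C)[C@@H]1CC[C@@H](C(=O)OC)[C@@H]2C=C | intermediate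
18 | tert-butyl 5-ethenyl-6-(hydroxymethyl)-1,4a-dimethyldecahydronaphthalene-1-carboxylate; 4β-CO2tBu, 5α-H, 8α-CH2OH, 9α-H, 10β-CH3 | C[C@]12CCC[C@](C)(C(=O)OC(C)(C)C)[C@@H]1CC[C@@H](CO)[C@@H]2C=C | intermediate
19 | 3-bromofuran-2(5H)-one | O=C1OCC=C1Br | starting material
20 | bis(9-BBN) adduct of 18 (C12 borane, C17 borinate) | C[C@]12CCC[C@](C)(C(=O)OC(C)(C)C)[C@@H]1CC[C@@H](COB3C4CCCC3CCC4)[C@@H]2CCB5C6CCCC5CCC6 | intermediate
21 | tert-butyl 6-(hydroxymethyl)-1,4a-dimethyl-5-[2-(2-oxo-2,5-dihydrofuran-3-yl)ethyl]decahydronaphthalene-1-carboxylate; configurations as in 22 | C[C@]12CCC[C@](C)(C(=O)OC(C)(C)C)[C@@H]1CC[C@@H](CO)[C@@H]2CCC1=CCOC1=O | intermediate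
22 | 6-(hydroxymethyl)-1,4a-dimethyl-5-[2-(2-oxo-2,5-dihydrofuran-3-yl)ethyl]decahydronaphthalene-1-carboxylic acid (CNP0562063.1); 4β-CO2H, 5α-H, 8β-H, 9α-H, 10β-CH3 | C[C@]12CCC[C@](C)(C(=O)O)[C@@H]1CC[C@@H](CO)[C@@H]2CCC1=CCOC1=O | target

## Step count and least certain steps

Total: 14 steps. Longest linear sequence: 14 steps (1 and 2 to 22).

**Step 7 (key step, proposed new method).** The most likely failure is hydrogen transfer from the stannane to the chelated C4 radical, or to the C10 radical at –78 °C, before ring closure; both radicals are long-lived only if the stannane concentration stays low, and tin species may also erode the facial control of the Lewis acid. Fallback: the cascade is split into two known operations. Starting from 10, the tin-free bromine-atom-transfer cyclisation under the same Mg(ClO4)2/bis(oxazoline) template, run at higher concentration, closes ring A only and gives the monocyclic tertiary bromide tert-butyl 3-bromo-2-[(3Z)-6-[(tert-butyldimethylsilyl)oxy]-3-(methoxycarbonyl)hex-3-en-1-yl]-3-methyl-6-oxocyclohexane-1-carboxylate F1 (C10 epimers). F1 is then heated with Bu3SnH/AIBN in benzene at 80 °C; the tertiary radical closes ring B by 6-endo conjugate addition under substrate control. The route is rejoined at 11.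

**Step 13.** The most likely failure is decomposition of the base-sensitive bromobutenolide, or protodeboronation, before the slow B-alkyl transmetalation. Fallback by enolate alkylation: starting from 16, iBu2AlH gives the bromo alcohol F2. TBSCl/imidazole gives the silyl ether F3. The lithium enolate of 3-(phenylsulfanyl)oxolan-2-one (LiN(iPr)2, THF/DMPU, NaI) is alkylated by F3 to the α-phenylsulfanyl lactone F4. Oxidation with mCPBA and sulfoxide elimination in hot toluene gives the butenolide F5. CF3CO2H then removes the silyl and tert-butyl groups together and rejoins the route at 22.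

**Step 9.** The most likely failure is slow hydrazone formation at the ketone flanked by quaternary C4, or elimination to an alkene during the diazene collapse. Fallback by radical deoxygenation: starting from 13, NaBH4 in MeOH gives the 3β-alcohol F6. NaH/CS2/MeI converts it into the xanthate F7. Bu3SnH/AIBN in toluene at 110 °C (Barton–McCombie) rejoins the route at 15.

**Step 3.** The most likely failure is incomplete conversion, over-oxidation to the enal, or attack at the allylic CH2 groups. Fallback by cleavage and rebuilding: starting from 5, ozonolysis with one equivalent of O3 (then Me2S) at the electron-rich alkene gives the aldehyde F8. Wittig reaction with 2-(triphenyl-λ5-phosphanylidene)propanal gives the E-enal F9. NaBH4/CeCl3·7H2O rejoins the route at 6.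

## Further compounds

F1 | step 7 | tert-butyl 3-bromo-2-[(3Z)-6-[(tert-butyldimethylsilyl)oxy]-3-(methoxycarbonyl)hex-3-en-1-yl]-3-methyl-6-oxocyclohexane-1-carboxylate (C10 epimers) | CC1(Br)CCC(=O)[C@@H](C(=O)OC(C)(C)C)[C@@H]1CC/C(C(=O)OC)=C/CCO[Si](C)(C)C(C)(C)C
F2 | step 13 | tert-butyl 5-(2-bromoethyl)-6-(hydroxymethyl)-1,4a-dimethyldecahydronaphthalene-1-carboxylate | C[C@]12CCC[C@](C)(C(=O)OC(C)(C)C)[C@@H]1CC[C@@H](CO)[C@@H]2CCBr
F3 | step 13 | tert-butyl 5-(2-bromoethyl)-6-{[(tert-butyldimethylsilyl)oxy]methyl}-1,4a-dimethyldecahydronaphthalene-1-carboxylate | C[C@]12CCC[C@](C)(C(=O)OC(C)(C)C)[C@@H]1CC[C@@H](CO[Si](C)(C)C(C)(C)C)[C@@H]2CCBr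
F4 | step 13 | tert-butyl 6-{[(tert-butyldimethylsilyl)oxy]methyl}-1,4a-dimethyl-5-{2-[2-oxo-3-(phenylsulfanyl)oxolan-3-yl]ethyl}decahydronaphthalene-1-carboxylate (C13 epimers) | C[C@]12CCC[C@](C)(C(=O)OC(C)(C)C)[C@@H]1CC[C@@H](CO[Si](C)(C)C(C)(C)C)[C@@H]2CCC1(Sc3ccccc3)CCOC1=O
F5 | step 13 | tert-butyl 6-{[(tert-butyldimethylsilyl)oxy]methyl}-1,4a-dimethyl-5-[2-(2-oxo-2,5-dihydrofuran-3-yl)ethyl]decahydronaphthalene-1-carboxylate | C[C@]12CCC[C@](C)(C(=O)OC(C)(C)C)[C@@H]1CC[C@@H](CO[Si](C)(C)C(C)(C)C)[C@@H]2CCC1=CCOC1=O
F6 | step 9 | 3β-alcohol from 13 (5-tert-butyl 2-methyl 1-{2-[(tert-butyldimethylsilyl)oxy]ethyl}-6-hydroxy-5,8a-dimethyldecahydronaphthalene-2,5-dicarboxylate) | C[C@]12CC[C@H](O)[C@](C)(C(=O)OC(C)(C)C)[C@@H]1CC[C@@H](C(=O)OC)[C@@H]2CCO[Si](C)(C)C(C)(C)C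
F7 | step 9 | S-methyl xanthate of F6 | C[C@]12CC[C@H](OC(=S)SC)[C@](C)(C(=O)OC(C)(C)C)[C@@H]1CC[C@@H](C(=O)OC)[C@@H]2CCO[Si](C)(C)C(C)(C)C
F8 | step 3 | methyl (2Z)-5-[(tert-butyldimethylsilyl)oxy]-2-(3-oxopropyl)pent-2-enoate | COC(=O)/C(CCC=O)=C\CCO[Si](C)(C)C(C)(C)C
F9 | step 3 | methyl (2Z)-5-[(tert-butyldimethylsilyl)oxy]-2-[(3E)-4-methyl-5-oxopent-3-en-1-yl]pent-2-enoate | COC(=O)/C(CC/C=C(\C)C=O)=C\CCO[Si](C)(C)C(C)(C)C
A1 | alternative 1 | (2Z,6E,10E)-1-(benzyloxy)-13-[(tert-butyldimethylsilyl)oxy]-2,6,10-trimethyltrideca-2,6,10-triene | C(OCc1ccccc1)/C(C)=C\CC/C(C)=C/CC/C(C)=C/CCO[Si](C)(C)C(C)(C)C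
A2 | alternative 1 | 19-(benzyloxy)-12-[(tert-butyldimethylsilyl)oxy]-13,14,15,16-tetranorlabd-8(17)-ene | C[C@]12CCC[C@](C)(COCc3ccccc3)[C@@H]1CCC(=C)[C@@H]2CCO[Si](C)(C)C(C)(C)C
A3 | alternative 2 | (S)-Wieland–Miescher ketone | C[C@]12CCC(=O)C=C1CCCC2=O
A4 | alternative 2 | 5-tert-butyl 2-methyl 5,8a-dimethyl-1-oxodecahydronaphthalene-2,5-dicarboxylate (C9 ketone, C8 ester) | C[C@]12CCC[C@](C)(C(=O)OC(C)(C)C)[C@@H]1CCC(C(=O)OC)C2=O
A5 | alternative 3 | podocarpic acid | C[C@]12CCC[C@](C)(C(=O)O)[C@@H]1CCc1ccc(O)cc12
A6 | alternative 3 | methyl 12-oxopodocarp-9(11)-en-19-oate (8β-H) | C[C@]12CCC[C@](C)(C(=O)OC)[C@@H]1CC[C@H]1CCC(=O)C=C12
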